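Ring A is not brought in as an arene but grown onto a finished ring C. Its pattern (OH at C5, H at C6, O at C7, OMe at C8) is that of a semisquarate, so C5–C8 come from benzyl semisquarate and C4a/C8a are the two unsubstituted carbons of a 2-aryl-3-benzyloxy-4-pyranone. The precursor is a 4-methoxy-3-benzyloxycyclobutenone carrying that pyranone at its quaternary carbon. On heating, 4π ring opening and 6π ring closure onto the pyranone CH forge the C4a–C5 bond and deliver ring A, with C5–OH and C8–OMe already differentiated, in one operation. Every other oxygen is masked as a benzyl ether, so one hydrogenolysis ends the synthesis.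

Key step: step 13

Remarks on the chemistry:
- The quaternary oxygen of the cyclobutenone is carried as a methyl ether and the vinylogous ester as a benzyl ester. The ring expansion then gives the C5 phenol and the C8 methyl ether directly, so no air-sensitive 5,8-hydroquinone has to be methylated selectively. The end game also needs no Lewis acid that could attack the C8 and C4′ methyl ethers.
- Pyranone locants are those of the free 2-aryl-4-pyranone. The metalated carbon is C6, and the carbon that closes ring A is C5 (C3 of the 4-oxo-4H-pyran-2-yl substituent, C4a of the chromone).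
- 3-Bromofuran replaces furan so that the extra oxidation level of the γ-pyranone comes with the starting material. No electrophilic halogen then meets the electron-rich ring B.

Step 1
Reactants: 1 methyl 3,5-dihydroxy-4-methoxybenzoate
Product: 2 methyl 3,5-bis(benzyloxy)-4-methoxybenzoate
Conditions: BnBr, K2CO3, DMF, 60 °C
Reagents that add atoms: benzyl bromide, BrCc1ccccc1
Why: Williamson etherification of both phenols under carbonate conditions that leave the methyl ester untouched.

Step 2
Reactants: 2 methyl 3,5-bis(benzyloxy)-4-methoxybenzoate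
Product: 3 [3,5-bis(benzyloxy)-4-methoxyphenyl]methanol
Conditions: LiAlH4, THF, 0 °C to rt; aqueous NaOH work-up
Reagents that add atoms: none
Why: Hydride reduction of an aryl ester to the benzylic alcohol, to which benzyl and methyl aryl ethers are inert.

Step 3
Reactants: 3 [3,5-bis(benzyloxy)-4-methoxyphenyl]methanol
Product: 4 3,5-bis(benzyloxy)-4-methoxybenzaldehyde
Conditions: MnO2 (activated, excess), CH2Cl2, rt
Reagents that add atoms: none
Why: Heterogeneous MnO2 oxidation of a benzylic alcohol, which stops at the aldehyde.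

Step 4
Reactants: 4 3,5-bis(benzyloxy)-4-methoxybenzaldehyde; 5 3-bromofuran
Product: 7 [3,5-bis(benzyloxy)-4-methoxyphenyl](3-bromofuran-2-yl)methanol (racemic), via 3-bromo-2-lithiofuran 6 (not isolated)
Conditions: LiN(iPr)2 (LDA), THF, −78 °C; then 4, −78 °C; NH4Cl (aq)
Reagents that add atoms: none
Why: Directed deprotonation of 3-bromofuran at C2 by the amide base (no bromine–lithium exchange) and 1,2-addition of the furyllithium to the non-enolisable aldehyde; the carbinol centre forms racemic and is erased in step 6.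

Step 5
Reactants: 7 [3,5-bis(benzyloxy)-4-methoxyphenyl](3-bromofuran-2-yl)methanol
Product: 8 2-[3,5-bis(benzyloxy)-4-methoxyphenyl]-4-bromo-6-hydroxy-2H-pyran-3(6H)-one (mixture of diastereomers)
Conditions: mCPBA, CH2Cl2, 0 °C to rt
Reagents that add atoms: 3-chloroperoxybenzoic acid (mCPBA), OOC(=O)c1cccc(Cl)c1
Why: Achmatowicz oxidative ring expansion, in which peracid oxidation of the furan gives a cis-enedione that the carbinol oxygen captures as the six-membered hemiacetal; a peracid is used because bromine-based oxidants would attack ring B, and both stereocentres are lost in step 6.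

Step 6
Reactants: 8 2-[3,5-bis(benzyloxy)-4-methoxyphenyl]-4-bromo-6-hydroxy-2H-pyran-3(6H)-one
Product: 9 2-[3,5-bis(benzyloxy)-4-methoxyphenyl]-3-hydroxy-4H-pyran-4-one
Conditions: 1 M H2SO4 (aq), 1,4-dioxane, 80 °C
Reagents that add atoms: water, O (supplies the C4 carbonyl oxygen; the anomeric hydroxyl leaves as water)
Why: Hydrolytic aromatisation known for 4-halo-6-hydroxy-2H-pyran-3(6H)-ones (maltol-type chemistry), in which loss of the anomeric hydroxyl and enolisation give a 4-bromo-3-hydroxypyrylium ion that water attacks at C4 with expulsion of bromide.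

Step 7
Reactants: 9 2-[3,5-bis(benzyloxy)-4-methoxyphenyl]-3-hydroxy-4H-pyran-4-one
Product: 10 3-(benzyloxy)-2-[3,5-bis(benzyloxy)-4-methoxyphenyl]-4H-pyran-4-one
Conditions: BnBr, K2CO3, DMF, 50 °C
Reagents that add atoms: benzyl bromide, BrCc1ccccc1
Why: Williamson benzylation of the acidic enolic 3-hydroxyl, the standard protection of 3-hydroxy-4-pyranones.

Step 8
Reactants: 11 squaric acid (3,4-dihydroxycyclobut-3-ene-1,2-dione)
Product: 12 dibenzyl squarate (3,4-bis(benzyloxy)cyclobut-3-ene-1,2-dione)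
Conditions: BnOH (excess), toluene, reflux, azeotropic removal of water
Reagents that add atoms: benzyl alcohol, OCc1ccccc1
Why: Fischer-type esterification of a strong vinylogous acid that catalyses its own reaction and is driven to the diester by removal of water.

Step 9
Reactants: 12 dibenzyl squarate
Product: 13 2,3-bis(benzyloxy)-4-hydroxycyclobut-2-en-1-one (racemic)
Conditions: LiAlH(OtBu)3, THF, −78 to −20 °C
Reagents that add atoms: none
Why: The hindered alkoxyaluminium hydride should reduce one squarate carbonyl by 1,2-addition and stop at the hydroxycyclobutenone, whose remaining carbonyl is a deactivated vinylogous ester; the racemic carbinol centre is removed in step 10.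

Step 10
Reactants: 13 2,3-bis(benzyloxy)-4-hydroxycyclobut-2-en-1-one
Product: 14 3-(benzyloxy)cyclobut-3-ene-1,2-dione (benzyl semisquarate)
Conditions: 12 M HCl (aq, few drops), CH2Cl2, rt
Reagents that add atoms: water, O (supplies the new carbonyl oxygen; the carbinol hydroxyl leaves as water)
Why: Acid-catalysed allylic transposition and elimination, in which ionisation of the carbinol gives an alkoxy-stabilised cyclobutenyl cation, water adds at the benzyloxy-bearing terminus and benzyl alcohol is expelled to leave the dione.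

Step 11
Reactants: 10 3-(benzyloxy)-2-[3,5-bis(benzyloxy)-4-methoxyphenyl]-4H-pyran-4-one; 14 3-(benzyloxy)cyclobut-3-ene-1,2-dione
Product: 16 3-(benzyloxy)-4-{5-(benzyloxy)-6-[3,5-bis(benzyloxy)-4-methoxyphenyl]-4-oxo-4H-pyran-2-yl}-4-hydroxycyclobut-2-en-1-one (racemic), via 6-lithiopyranone 15 (not isolated)
Conditions: LiTMP (lithium 2,2,6,6-tetramethylpiperidide), THF, −78 °C, short metalation; then 14 (1.5 equiv), −78 °C; NH4Cl (aq) at −78 °C
Reagents that add atoms: none
Why: LiTMP should remove the pyranone proton next to the ring oxygen (C6, the position type at which chromones are lithiated at C2), and the vinyllithium should add 1,2 to the ketone-like carbonyl of 14 beside the benzyloxy-bearing carbon, the other carbonyl being a deactivated vinylogous ester (organolithium addition to a cyclobutenedione); the quaternary carbinol centre forms racemic and later becomes aromatic C8.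

Step 12
Reactants: 16 3-(benzyloxy)-4-{5-(benzyloxy)-6-[3,5-bis(benzyloxy)-4-methoxyphenyl]-4-oxo-4H-pyran-2-yl}-4-hydroxycyclobut-2-en-1-one
Product: 17 3-(benzyloxy)-4-{5-(benzyloxy)-6-[3,5-bis(benzyloxy)-4-methoxyphenyl]-4-oxo-4H-pyran-2-yl}-4-methoxycyclobut-2-en-1-one (racemic)
Conditions: MeI (excess), Ag2O, 4 Å molecular sieves, MeCN, rt, dark
Reagents that add atoms: iodomethane, CI
Why: Purdie methylation etherifies the tertiary carbinol without a strong base, so the base-sensitive hydroxycyclobutenone is not opened, and iodomethane is too weak an electrophile to O-methylate the pyranone carbonyl.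

Step 13
Reactants: 17 3-(benzyloxy)-4-{5-(benzyloxy)-6-[3,5-bis(benzyloxy)-4-methoxyphenyl]-4-oxo-4H-pyran-2-yl}-4-methoxycyclobut-2-en-1-one
Product: 20 3,7-bis(benzyloxy)-2-[3,5-bis(benzyloxy)-4-methoxyphenyl]-5-hydroxy-8-methoxy-4H-chromen-4-one, via (Z)-dienylketene 18 (not isolated), via 4aH-chromene-4,5-dione tautomer 19 (not isolated)
Conditions: p-xylene (degassed, dry, 0.01 M), 135 °C, argon
Reagents that add atoms: none
Why: Heating cleaves the C(=O)–C(OMe) bond of the cyclobutenone by conrotatory 4π electrocyclic opening, and because the methoxy donor on the sp3 carbon rotates outward the pyranonyl group turns inward, giving the (Z)-dienylketene 18 with its ketene carbon beside the free pyranone CH. Ring A then closes by thermal disrotatory 6π electrocyclisation across the ketene C=C, the C(OBn)=C(OMe) bond and the pyranone C=C, which forms the C4a–C5 bond and the 4aH-dienone 19; enolisation of the doubly activated C4a–H aromatises it to the chelated 5-hydroxy arene 20. The closest known reaction type is the thermal ring expansion of squarate-derived 4-aryl-, 4-heteroaryl- and 4-alkenyl-4-alkoxy (or hydroxy) cyclobutenones to annulated hydroquinone derivatives; a 4-oxopyran-2-yl group has not itself served as the unsaturated arm, which is why the risk of the route sits here. No stereocentre survives, since the quaternary carbon of 17 becomes aromatic C8 and the transient C4a centre of 19 is lost on tautomerisation. The step needs torquoselectivity, secured by the alkoxy substituent (a ketene from the wrong rotation cannot be trapped by a methyl ether and should simply reclose), and regiochemistry, secured because only one pyranone carbon is free to close the ring and step 11 fixed the order ketene C, CH, C–OBn, C–OMe that maps onto C5, C6, C7, C8. High dilution in dry, degassed solvent should keep the ketene from dimerising or being captured by water.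

Step 14
Reactants: 20 3,7-bis(benzyloxy)-2-[3,5-bis(benzyloxy)-4-methoxyphenyl]-5-hydroxy-8-methoxy-4H-chromen-4-one
Product: 21 3,5,7-trihydroxy-2-(3,5-dihydroxy-4-methoxyphenyl)-8-methoxy-4H-chromen-4-one
Conditions: H2 (1 atm), 10% Pd/C, THF/MeOH, rt
Reagents that add atoms: none
Why: Catalytic hydrogenolysis cleaves all four benzyl ethers under neutral conditions that leave the two methyl ethers and the chromone untouched.

Compound list
1 | methyl 3,5-dihydroxy-4-methoxybenzoate | COC(=O)c1cc(O)c(OC)c(O)c1 | starting material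
2 | methyl 3,5-bis(benzyloxy)-4-methoxybenzoate | COC(=O)c1cc(OCc2ccccc2)c(OC)c(OCc2ccccc2)c1 | intermediate
3 | [3,5-bis(benzyloxy)-4-methoxyphenyl]methanol | OCc1cc(OCc2ccccc2)c(OC)c(OCc2ccccc2)c1 | intermediate
4 | 3,5-bis(benzyloxy)-4-methoxybenzaldehyde | O=Cc1cc(OCc2ccccc2)c(OC)c(OCc2ccccc2)c1 | intermediate
5 | 3-bromofuran | Brc1ccoc1 | starting material
6 | 3-bromo-2-lithiofuran (formed in the flask) | [Li]c1occc1Br | intermediate
7 | [3,5-bis(benzyloxy)-4-methoxyphenyl](3-bromofuran-2-yl)methanol (racemic) | OC(c1occc1Br)c1cc(OCc2ccccc2)c(OC)c(OCc2ccccc2)c1 | intermediate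
8 | 2-[3,5-bis(benzyloxy)-4-methoxyphenyl]-4-bromo-6-hydroxy-2H-pyran-3(6H)-one (mixture of diastereomers, each racemic) | OC1C=C(Br)C(=O)C(c2cc(OCc3ccccc3)c(OC)c(OCc3ccccc3)c2)O1 | intermediate
9 | 2-[3,5-bis(benzyloxy)-4-methoxyphenyl]-3-hydroxy-4H-pyran-4-one | O=c1ccoc(-c2cc(OCc3ccccc3)c(OC)c(OCc3ccccc3)c2)c1O | intermediate
10 | 3-(benzyloxy)-2-[3,5-bis(benzyloxy)-4-methoxyphenyl]-4H-pyran-4-one | O=c1ccoc(-c2cc(OCc3ccccc3)c(OC)c(OCc3ccccc3)c2)c1OCc1ccccc1 | intermediate
11 | squaric acid (3,4-dihydroxycyclobut-3-ene-1,2-dione) | O=C1C(O)=C(O)C1=O | starting material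
12 | dibenzyl squarate (3,4-bis(benzyloxy)cyclobut-3-ene-1,2-dione) | O=C1C(=O)C(OCc2ccccc2)=C1OCc1ccccc1 | intermediate
13 | 2,3-bis(benzyloxy)-4-hydroxycyclobut-2-en-1-one (racemic) | O=C1C(OCc2ccccc2)=C(OCc2ccccc2)C1O | intermediate
14 | 3-(benzyloxy)cyclobut-3-ene-1,2-dione (benzyl semisquarate) | O=C1C=C(OCc2ccccc2)C1=O | intermediate
15 | {5-(benzyloxy)-6-[3,5-bis(benzyloxy)-4-methoxyphenyl]-4-oxo-4H-pyran-2-yl}lithium (formed in the flask) | [Li]c1cc(=O)c(OCc2ccccc2)c(-c2cc(OCc3ccccc3)c(OC)c(OCc3ccccc3)c2)o1 | intermediate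
16 | 3-(benzyloxy)-4-{5-(benzyloxy)-6-[3,5-bis(benzyloxy)-4-methoxyphenyl]-4-oxo-4H-pyran-2-yl}-4-hydroxycyclobut-2-en-1-one (racemic) | O=C1C=C(OCc2ccccc2)C1(O)c1cc(=O)c(OCc2ccccc2)c(-c2cc(OCc3ccccc3)c(OC)c(OCc3ccccc3)c2)o1 | intermediate
17 | 3-(benzyloxy)-4-{5-(benzyloxy)-6-[3,5-bis(benzyloxy)-4-methoxyphenyl]-4-oxo-4H-pyran-2-yl}-4-methoxycyclobut-2-en-1-one (racemic; precursor of the key step) | O=C1C=C(OCc2ccccc2)C1(OC)c1cc(=O)c(OCc2ccccc2)c(-c2cc(OCc3ccccc3)c(OC)c(OCc3ccccc3)c2)o1 | intermediate
18 | (Z)-3-(benzyloxy)-4-{5-(benzyloxy)-6-[3,5-bis(benzyloxy)-4-methoxyphenyl]-4-oxo-4H-pyran-2-yl}-4-methoxybuta-1,3-dien-1-one (dienylketene, formed in the flask) | O=C=C/C(OCc1ccccc1)=C(/OC)c1cc(=O)c(OCc2ccccc2)c(-c2cc(OCc3ccccc3)c(OC)c(OCc3ccccc3)c2)o1 | intermediate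
19 | 3,7-bis(benzyloxy)-2-[3,5-bis(benzyloxy)-4-methoxyphenyl]-8-methoxy-4aH-chromene-4,5-dione (racemic, formed in the flask) | O=C1C=C(OCc2ccccc2)C(OC)=C2OC(-c3cc(OCc4ccccc4)c(OC)c(OCc4ccccc4)c3)=C(OCc3ccccc3)C(=O)C12 | intermediate
20 | 3,7-bis(benzyloxy)-2-[3,5-bis(benzyloxy)-4-methoxyphenyl]-5-hydroxy-8-methoxy-4H-chromen-4-one | O=c1c(OCc2ccccc2)c(-c2cc(OCc3ccccc3)c(OC)c(OCc3ccccc3)c2)oc2c(OC)c(OCc3ccccc3)cc(O)c12 | intermediate
21 | 3,5,7-trihydroxy-2-(3,5-dihydroxy-4-methoxyphenyl)-8-methoxy-4H-chromen-4-one (no stereocentre) | COc1c(O)cc(-c2oc3c(OC)c(O)cc(O)c3c(=O)c2O)cc1O | target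

Total step count: 14.
Longest linear sequence: 11 steps (steps 1–7 and 11–14). The squarate branch (steps 8–10) joins at step 11.

Steps most likely to fail

1. Step 13. Ring opening may be followed by only slow closure onto the cross-conjugated pyranone double bond. The ketene would then revert, dimerise or be intercepted by traces of water, or the strained precursor would degrade at the temperature needed. The fallback gives up the annulation, takes ring A from an aromatic building block and closes ring C last; it sets out from 4 and comes back at 21.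
   - Claisen–Schmidt condensation of 4 with commercial 1-[2,4-bis(benzyloxy)-6-hydroxyphenyl]ethan-1-one (KOH, EtOH/THF, rt) should give the chalcone (E)-1-[2,4-bis(benzyloxy)-6-hydroxyphenyl]-3-[3,5-bis(benzyloxy)-4-methoxyphenyl]prop-2-en-1-one F1.
   - Algar–Flynn–Oyamada oxidative cyclisation (H2O2, NaOH, MeOH/THF, 0 °C to rt) should give 5,7-bis(benzyloxy)-2-[3,5-bis(benzyloxy)-4-methoxyphenyl]-3-hydroxy-4H-chromen-4-one F2. Aurone formation is the competing path to be expected with a 6′-alkoxychalcone.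
   - Benzylation (BnBr, K2CO3, DMF) should give 3,5,7-tris(benzyloxy)-2-[3,5-bis(benzyloxy)-4-methoxyphenyl]-4H-chromen-4-one F3.
   - Electrophilic bromination (N-bromosuccinimide, DMF, rt) should go to C8, the position 5,7-dialkoxyflavones offer to electrophiles, giving 3,5,7-tris(benzyloxy)-2-[3,5-bis(benzyloxy)-4-methoxyphenyl]-8-bromo-4H-chromen-4-one F4.
   - Ullmann-type methoxylation (NaOMe, CuBr, MeOH/DMF, 110 °C) should give 3,5,7-tris(benzyloxy)-2-[3,5-bis(benzyloxy)-4-methoxyphenyl]-8-methoxy-4H-chromen-4-one F5.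
   - Hydrogenolysis of its five benzyl ethers (H2, 10% Pd/C, THF/MeOH) leads back to 21.

2. Step 11. Deprotonation may be incomplete or unselective, the lithiated pyranone may add to a second pyranone molecule before the electrophile is present, or it may act as a base or conjugate donor toward the semisquarate instead of adding to its ketone carbonyl. The fallback makes the nucleophile by halogen–metal exchange from an isolated iodide; it sets out from 10 and comes back at 16.
   - Zincation with TMPZnCl·LiCl (THF, rt) should give the thermally stable, non-self-condensing {5-(benzyloxy)-6-[3,5-bis(benzyloxy)-4-methoxyphenyl]-4-oxo-4H-pyran-2-yl}zinc chloride F6.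
   - Iodolysis (I2, THF) should give 3-(benzyloxy)-2-[3,5-bis(benzyloxy)-4-methoxyphenyl]-6-iodo-4H-pyran-4-one F7, which is purified.
   - Iodine–magnesium exchange (iPrMgCl·LiCl, THF, −78 °C) should then form {5-(benzyloxy)-6-[3,5-bis(benzyloxy)-4-methoxyphenyl]-4-oxo-4H-pyran-2-yl}magnesium chloride F8 in the absence of amine and of unmetalated pyranone.
   - Addition of this softer, less basic nucleophile to 14 at −78 °C leads back to 16.

3. Step 6. In hot aqueous acid the bromo-enone hemiacetal may oligomerise through its pyrylium and oxidopyrylium forms, or lose benzyl ethers, faster than water displaces bromide at C4. The fallback brings in the C4 oxygen as an epoxide instead of through a halide; it sets out from 4 and comes back at 9.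
   - Furan and n-BuLi (THF, 0 °C) give 2-furyllithium F9, which should add to 4 to give [3,5-bis(benzyloxy)-4-methoxyphenyl](furan-2-yl)methanol F10 (racemic).
   - Achmatowicz oxidation (mCPBA, CH2Cl2, 0 °C) should give 2-[3,5-bis(benzyloxy)-4-methoxyphenyl]-6-hydroxy-2H-pyran-3(6H)-one F11.
   - The hemiacetal is capped (HC(OMe)3, cat. BF3·OEt2, Et2O, 0 °C) as 2-[3,5-bis(benzyloxy)-4-methoxyphenyl]-6-methoxy-2H-pyran-3(6H)-one F12.
   - Weitz–Scheffer epoxidation of the enone (H2O2, NaOH, MeOH, 0 °C) should give 2-[3,5-bis(benzyloxy)-4-methoxyphenyl]-4,5-epoxy-6-methoxytetrahydro-2H-pyran-3-one F13.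
   - Acid (TsOH, toluene, 80 °C) should isomerise the epoxy ketone to the diosphenol and expel methanol, which leads back to 9.

Further compounds
F1 | step 13 | (E)-1-[2,4-bis(benzyloxy)-6-hydroxyphenyl]-3-[3,5-bis(benzyloxy)-4-methoxyphenyl]prop-2-en-1-one | O=C(/C=C/c1cc(OCc2ccccc2)c(OC)c(OCc2ccccc2)c1)c1c(O)cc(OCc2ccccc2)cc1OCc1ccccc1
F2 | step 13 | 5,7-bis(benzyloxy)-2-[3,5-bis(benzyloxy)-4-methoxyphenyl]-3-hydroxy-4H-chromen-4-one | O=c1c(O)c(-c2cc(OCc3ccccc3)c(OC)c(OCc3ccccc3)c2)oc2cc(OCc3ccccc3)cc(OCc3ccccc3)c12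
F3 | step 13 | 3,5,7-tris(benzyloxy)-2-[3,5-bis(benzyloxy)-4-methoxyphenyl]-4H-chromen-4-one | O=c1c(OCc2ccccc2)c(-c2cc(OCc3ccccc3)c(OC)c(OCc3ccccc3)c2)oc2cc(OCc3ccccc3)cc(OCc3ccccc3)c12
F4 | step 13 | 3,5,7-tris(benzyloxy)-2-[3,5-bis(benzyloxy)-4-methoxyphenyl]-8-bromo-4H-chromen-4-one | O=c1c(OCc2ccccc2)c(-c2cc(OCc3ccccc3)c(OC)c(OCc3ccccc3)c2)oc2c(Br)c(OCc3ccccc3)cc(OCc3ccccc3)c12
F5 | step 13 | 3,5,7-tris(benzyloxy)-2-[3,5-bis(benzyloxy)-4-methoxyphenyl]-8-methoxy-4H-chromen-4-one | O=c1c(OCc2ccccc2)c(-c2cc(OCc3ccccc3)c(OC)c(OCc3ccccc3)c2)oc2c(OC)c(OCc3ccccc3)cc(OCc3ccccc3)c12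
F6 | step 11 | {5-(benzyloxy)-6-[3,5-bis(benzyloxy)-4-methoxyphenyl]-4-oxo-4H-pyran-2-yl}zinc chloride | Cl[Zn]c1cc(=O)c(OCc2ccccc2)c(-c2cc(OCc3ccccc3)c(OC)c(OCc3ccccc3)c2)o1
F7 | step 11 | 3-(benzyloxy)-2-[3,5-bis(benzyloxy)-4-methoxyphenyl]-6-iodo-4H-pyran-4-one | Ic1cc(=O)c(OCc2ccccc2)c(-c2cc(OCc3ccccc3)c(OC)c(OCc3ccccc3)c2)o1
F8 | step 11 | {5-(benzyloxy)-6-[3,5-bis(benzyloxy)-4-methoxyphenyl]-4-oxo-4H-pyran-2-yl}magnesium chloride | Cl[Mg]c1cc(=O)c(OCc2ccccc2)c(-c2cc(OCc3ccccc3)c(OC)c(OCc3ccccc3)c2)o1
F9 | step 6 | 2-furyllithium | [Li]c1ccco1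
F10 | step 6 | [3,5-bis(benzyloxy)-4-methoxyphenyl](furan-2-yl)methanol (racemic) | OC(c1ccco1)c1cc(OCc2ccccc2)c(OC)c(OCc2ccccc2)c1
F11 | step 6 | 2-[3,5-bis(benzyloxy)-4-methoxyphenyl]-6-hydroxy-2H-pyran-3(6H)-one (mixture of diastereomers) | OC1C=CC(=O)C(c2cc(OCc3ccccc3)c(OC)c(OCc3ccccc3)c2)O1
F12 | step 6 | 2-[3,5-bis(benzyloxy)-4-methoxyphenyl]-6-methoxy-2H-pyran-3(6H)-one (mixture of diastereomers) | COC1C=CC(=O)C(c2cc(OCc3ccccc3)c(OC)c(OCc3ccccc3)c2)O1
F13 | step 6 | 2-[3,5-bis(benzyloxy)-4-methoxyphenyl]-4,5-epoxy-6-methoxytetrahydro-2H-pyran-3-one (mixture of diastereomers) | COC1OC(c2cc(OCc3ccccc3)c(OC)c(OCc3ccccc3)c2)C(=O)C2OC12
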